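The numbers in the tables are calculated from invented constants; noise was put on by code.

**Two clocks.** Temperature moves two things in the earlier runs: how fast product appears and how soon it stops appearing. I want the product in larch, oak and cedar at the end of 2.0 h, so I ask which comes first in each flask, the stall or the end of the time.

| setting | alpha | zeta | larch | oak | cedar |
|---|---|---|---|---|---|
| substrate | 0.069 M | 0.069 M | 0.069 M | 0.069 M | 0.069 M |
| coupling partner | 0.055 M | 0.12 M | 0.0828 M | 0.0828 M | 0.0828 M |
| catalyst | 3 mM | 3 mM | 3.0 mM | 3.0 mM | 3.0 mM |
| temperature | 40 °C | 62 °C | 70 °C | 50 °C | 30 °C |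
| remark | run made earlier | run made earlier |  |  |  |
| time |  |  | 2.0 h | 2.0 h | 2.0 h |

- alpha (time / h: product / %, substrate / %): 0.417: 5.9, 64.3; 0.833: 13.3, 50.8; 2.00: 26.3, 37.5; 6.00: 40.6, 27.8
- zeta (time / min: product / %, substrate / %): 20.0: 22.6, 52.5; 40.0: 29.9, 47.3; 50.0: 30.9, 46.0; 80.0: 33.3, 44.7

(each reading ± 0.5 percentage points)

- which flask leads in amount of product, in percent of the substrate charged ("all alike" within 1.5 percentage points) (larch / oak / cedar / all alike)
- how much product is there at the end, in percent of the substrate charged: larch
- how much product is there at the end, in percent of the substrate charged: oak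
- how much product is there at the end, in percent of the substrate charged: cedar

- the numbers in the tables scatter with a standard deviation of 0.5 percentage points

**Stall constant.** I compare two late slopes of each product curve. The rate falls at 0.440 h⁻¹ in alpha and 2.60 h⁻¹ in zeta. A flask has then reached the fraction 1 − exp(−constant × time) of its ceiling. Two runs are a thin base, but I take the logarithm as straight in temperature. That gives 4.97 h⁻¹ for larch, 0.987 h⁻¹ for oak and 0.196 h⁻¹ for cedar, and this last figure is cedar's stall constant, my interpolated estimate of the fractional fall of the late product rate per hour. Multiplied by the time, cedar's is 0.392, less than one, while oak's is 1.97 and larch's 9.94, both more than one. Control changes hands between cedar and oak.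

**The ceilings.** Dividing each last reading by its fraction gives ceilings of 43.7% in alpha and 34.4% in zeta. Yet zeta had more coupling partner than alpha, so I let temperature lower the ceiling per partner. I take the ceiling as proportional to the partner charged. A dying catalyst could draw the same curves, and these two runs can't separate the two, so larch is exposed to that doubt. The same interpolation gives 16.4% for larch, 41.4% for oak and 105% for cedar. Cedar's figure is more than the charge, so it can't stand. Substrate and product together come to 68.4% at the last alpha reading, and I use that as cedar's ceiling, though the missing material may yet drain.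

**My reckoning.** Ceiling times fraction gives 16.4% for larch, 35.6% for oak and 22.2% for cedar, so oak leads.

**The result.** The forecast names oak, with 17% for larch, 39% for oak and 15% for cedar, on the ground that “Cold is simply too slow”, against my own cedar figure above. The flasks give 17.3% in larch, 37.7% in oak and 22.6% in cedar, so oak leads.

    substrate + catalyst ⇌ catalyst + intermediate (K = 0.430, k = 0.210 M⁻¹ s⁻¹, Ea = 66.0 kJ mol⁻¹, ΔH = −36.0 kJ mol⁻¹)
    coupling partner + catalyst + intermediate → catalyst + product (k = 3.50 M⁻² s⁻¹, Ea = 55.0 kJ mol⁻¹)
    substrate ⇌ dormant form (K = 0.310, k = 3.30 × 10⁻⁴ s⁻¹, Ea = 88.0 kJ mol⁻¹, ΔH = −23.0 kJ mol⁻¹)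
    coupling partner → decomposed reagent (k = 2.00 × 10⁻⁴ s⁻¹, Ea = 95.0 kJ mol⁻¹)
    (constants at 50 °C)

**Longer cedar.** Cedar is the flask still short of its stall, so its constant should tell how it goes on. Left until 5.0 h, with 0.196 h⁻¹, its fraction of the ceiling grows by a factor 1.93. Applied to the 22.6% it holds at 2.0 h, that gives 43.6%. The flask read at that time holds 45.9% of product, with 15.7% as intermediate and coupling partner at 38.9% of its own charge.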